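**Retrosynthetic overview**
1. The acyl groups and the γ-lactone are installed last; the C7/C8 oxygens and the lactone come from osmylation of a (7Z)-alkene and oxidative lactonisation of the ten-membered carbocycle 28.
2. Key disconnection C9–C10: the homoallylic alcohol unit C9(OH)–C10–C11=C12 at the ring-A fusion is the retron of a [2,3]-Wittig shift. A temporary C12–O–C9 ether (a 13-membered ring bridging C1 and C12 of ring A) holds a C9 carbanion, stabilised by the C5=C6–C7=C8 diene, under the β face of C10. The tether is cleaved in the same step and its oxygen becomes the C9 hydroxyl.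
3. The 13-membered ether 26 comes from Williamson union (O12–C9) of ring-A alcohol 18 with dienyl bromide 10, then B-alkyl Suzuki–Miyaura macrocyclisation (C4–C5).
4. Ring A: L-erythronolactone acetonide (C11–C14) plus isoprene monoxide (C1, C2, C10, C15) by iridium-catalysed tert-(hydroxy)prenylation, then ring-closing metathesis (C10=C11). Side chain: Roche ester (C17–C19) via a 4-substituted butenolide (C6–C9) and iodo-olefination (C5, C16).
5. Order of ring formation: ring A (step 12), 13-membered ether (step 21), ten-membered carbocycle (step 22), γ-lactone (step 25).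

Key step: step 22

Assumptions: briarane numbering C1–C20 is used for all intermediates, β is the ring-A face carrying the C15 methyl, and BDA is the butane-2,3-diacetal bridging O13 and O14. The (R)-Tol-BINAP iridium catalyst of step 11 is taken to give the C14/C1 configuration drawn; if its sense of induction is the reverse, the (S)-ligand is used.

**Route**

Step 1
Reactants: 1 methyl (S)-3-hydroxy-2-methylpropanoate
Product: 2 methyl (S)-3-(tert-butyldimethylsilyloxy)-2-methylpropanoate
Conditions: TBSCl, imidazole, CH2Cl2, 0 °C to rt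
Reagents that add atoms: tert-butyldimethylsilyl chloride C[Si](C)(Cl)C(C)(C)C
Why: Standard silylation of the primary alcohol; the future C17 stereocentre is not involved.

Step 2
Reactants: 2 silyl ether ester
Product: 3 (S)-3-(tert-butyldimethylsilyloxy)-2-methylpropanal
Conditions: i-Bu2AlH, CH2Cl2, −78 °C; Rochelle salt work-up
Reagents that add atoms: none
Why: Low-temperature DIBAL-H reduction stops at the aldehyde through the stable tetrahedral aluminate; the α-stereocentre is kept by using the aldehyde at once.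

Step 3
Reactants: 3 aldehyde
Product: 4 (R)-tert-butyldimethyl[(2-methylbut-3-yn-1-yl)oxy]silane
Conditions: dimethyl (1-diazo-2-oxopropyl)phosphonate, K2CO3, MeOH, 0 °C to rt
Reagents that add atoms: dimethyl (1-diazo-2-oxopropyl)phosphonate COP(=O)(OC)C(=[N+]=[N-])C(C)=O
Why: Ohira–Bestmann (Seyferth–Gilbert) homologation gives the terminal alkyne under mild carbonate conditions that should not epimerise the α-stereocentre.

Step 4
Reactants: 4 alkyne
Product: 5 methyl (R)-5-(tert-butyldimethylsilyloxy)-4-methylpent-2-ynoate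
Conditions: n-BuLi, THF, −78 °C; then ClCO2Me
Reagents that add atoms: methyl chloroformate COC(=O)Cl
Why: Acylation of the lithium acetylide with a chloroformate gives the ynoate (C6–C8 with C17 attached).

Step 5
Reactants: 5 ynoate
Product: 7 butenolide 4-[(2R)-1-(tert-butyldimethylsilyloxy)propan-2-yl]furan-2(5H)-one, via hydroxy ester 6 (not isolated)
Conditions: hν (350 nm), benzophenone (sensitiser), MeOH, rt
Reagents that add atoms: methanol CO
Why: Sensitised photoaddition of methanol to the ynoate: the hydroxymethyl radical adds to the β-carbon (C8), the adducts equilibrate under irradiation and the Z isomer lactonises, fixing C9 cis to C6; no stereocentre is formed.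

Step 6
Reactants: 7 butenolide
Product: 8 lactol (2,5-dihydrofuran-2-ol, anomer mixture)
Conditions: i-Bu2AlH (1.1 equiv), CH2Cl2, −78 °C; neutral work-up, used at once
Reagents that add atoms: none
Why: Partial DIBAL-H reduction of the lactone to the lactol, which is telescoped to avoid dehydration to the furan.

Step 7
Reactants: 8 lactol
Product: 9 (2Z,4Z)-2-[(2R)-1-(tert-butyldimethylsilyloxy)propan-2-yl]-5-iodohexa-2,4-dien-1-ol
Conditions: EtPPh3I, n-BuLi, THF, 0 °C; I2, −78 °C; NaHMDS, −78 °C; then 8, −78 to −30 °C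
Reagents that add atoms: ethyltriphenylphosphonium iodide CC[P+](c1ccccc1)(c1ccccc1)c1ccccc1.[I-]; iodine II
Why: Wittig olefination of the open (Z)-4-hydroxy-enal form with the α-iodo ylide (Stork–Zhao-type iodoalkylidenation) should give the (Z)-vinyl iodide (iodine cis to C7) under kinetic control, while the (Z)-C7=C8 geometry is inherited from the butenolide ring.

Step 8
Reactants: 9 dienol
Product: 10 dienyl bromide tert-butyl{[(2R,3Z,5Z)-3-(bromomethyl)-6-iodo-2-methylhepta-3,5-dien-1-yl]oxy}dimethylsilane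
Conditions: CBr4, PPh3, CH2Cl2, 0 °C
Reagents that add atoms: tetrabromomethane BrC(Br)(Br)Br
Why: Appel bromination of the primary allylic alcohol (SN2 at CH2) leaves both alkene geometries intact.

Step 9
Reactants: 11 2,3-O-isopropylidene-L-erythronolactone
Product: 12 methyl hemiketal (1-deoxy-3,4-O-isopropylidene-L-erythro-pent-2-ulofuranose, anomer mixture)
Conditions: MeLi (1.05 equiv), THF, −78 °C; then H2O
Reagents that add atoms: methyllithium [Li]C
Why: Mono-addition of methyllithium to the lactone gives the stable hemiketal (C20 introduced on C11).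

Step 10
Reactants: 12 hemiketal
Product: 13 [(4S,5R)-2,2-dimethyl-5-(prop-1-en-2-yl)-1,3-dioxolan-4-yl]methanol
Conditions: MePPh3Br, KOt-Bu, THF, 0 °C to reflux
Reagents that add atoms: methyltriphenylphosphonium bromide C[P+](c1ccccc1)(c1ccccc1)c1ccccc1.[Br-]
Why: Wittig methylenation through the open hydroxy-ketone form with excess ylide; the cis-dioxolane (C12, C13) is retained.

Step 11
Reactants: 13 alkenol; 14 2-methyl-2-vinyloxirane (isoprene monoxide)
Product: 15 (1R,2S)-1-[(4S,5R)-2,2-dimethyl-5-(prop-1-en-2-yl)-1,3-dioxolan-4-yl]-2-methyl-2-vinylpropane-1,3-diol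
Conditions: [Ir(cod)Cl]2, (R)-Tol-BINAP, 4-cyano-3-nitrobenzoic acid, allyl acetate, Cs2CO3 (preformed cyclometallated catalyst), K3PO4 (5 mol%), THF, 60 °C
Reagents that add atoms: none
Why: Redox-triggered carbonyl addition (Krische tert-(hydroxy)prenylation): the primary alcohol is dehydrogenated to the aldehyde, which is captured through a closed chair transition state by the (E)-σ-allyliridium from isoprene monoxide, so that C14 and the quaternary C1 arise together with O14 anti to the CH2OH group (future C2) and with the absolute sense set by the ligand, which must override the Felkin preference of the α-alkoxy aldehyde.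

Step 12
Reactants: 15 diol
Product: 16 ring-A acetonide diol
Conditions: second-generation Grubbs catalyst (H2IMes)(PCy3)Cl2Ru=CHPh (5 mol%), CH2Cl2, 40 °C
Reagents that add atoms: none
Why: Ring-closing metathesis of the isopropenyl and vinyl groups closes ring A as the trisubstituted C10=C11 cyclohexene; no stereocentre is touched.

Step 13
Reactants: 16 ring-A diol
Product: 17 ring-A hydroxy aldehyde
Conditions: TEMPO (10 mol%), PhI(OAc)2, CH2Cl2, rt
Reagents that add atoms: none
Why: TEMPO/PhI(OAc)2 oxidises the primary alcohol selectively in the presence of the secondary C14 hydroxyl; the α-quaternary aldehyde cannot epimerise.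

Step 14
Reactants: 17 hydroxy aldehyde
Product: 18 ring-A BDA alcohol
Conditions: butane-2,3-dione, HC(OMe)3, camphorsulfonic acid (cat.), MeOH, reflux
Reagents that add atoms: butane-2,3-dione CC(=O)C(C)=O; methanol CO; trimethyl orthoformate COC(OC)OC
Why: Acid-catalysed acetal exchange: the isopropylidene group is methanolysed and the butane-2,3-diacetal forms selectively on the trans-diequatorial 13,14-diol and not on the cis 12,13-diol (Ley diacetal, as with shikimate esters; both methoxy groups axial), while the aldehyde becomes its dimethyl acetal, leaving O12–H as the only free hydroxyl.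

Step 15
Reactants: 18 ring-A BDA alcohol; 10 dienyl bromide
Product: 19 ether acetal
Conditions: NaH, Bu4NI (cat.), THF/DMF, 0 °C to rt
Reagents that add atoms: none
Why: Williamson etherification: the sodium alkoxide of O12 displaces the primary allylic bromide (SN2), installing the C12–O–C9 tether.

Step 16
Reactants: 19 ether acetal
Product: 20 ether aldehyde
Conditions: pyridinium p-toluenesulfonate, acetone/H2O, 40 °C
Reagents that add atoms: water O
Why: Mild acid hydrolysis of the dimethyl acetal; the anomerically stabilised BDA acetal and the silyl ether should survive.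

Step 17
Reactants: 20 ether aldehyde
Product: 21 allylic alcohols (C2 epimers)
Conditions: CH2=CHMgBr, THF, −78 to −20 °C; aq. NH4Cl
Reagents that add atoms: vinylmagnesium bromide C=C[Mg]Br
Why: Grignard addition to the neopentyl aldehyde brings in C3 and C4; the C2 configuration is not controlled here and is erased in step 18.

Step 18
Reactants: 21 allylic alcohols
Product: 22 vinyl ketone
Conditions: Dess–Martin periodinane, CH2Cl2, 0 °C to rt
Reagents that add atoms: none
Why: Dess–Martin oxidation of the secondary allylic alcohol under neutral conditions gives the enone without touching the iodo-diene.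

Step 19
Reactants: 22 vinyl ketone
Product: 23 (2S)-allylic alcohol
Conditions: (R)-2-methyl-CBS-oxazaborolidine (0.5 equiv), catecholborane, toluene, −78 °C
Reagents that add atoms: none
Why: Corey–Bakshi–Shibata reduction: the ketone binds with the quaternary C1 as the large and the vinyl group as the small substituent, so the (R)-catalyst should deliver the (2S)-alcohol; catecholborane at −78 °C keeps the reduction 1,2.

Step 20
Reactants: 23 (2S)-allylic alcohol
Product: 24 (2S)-PMB ether
Conditions: NaH, 4-methoxybenzyl chloride, Bu4NI (cat.), DMF, 0 °C to rt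
Reagents that add atoms: 4-methoxybenzyl chloride COc1ccc(CCl)cc1
Why: Williamson protection of O2 as the PMB ether, which is removable oxidatively later.

Step 21
Reactants: 24 (2S)-PMB ether
Product: 26 bridged 13-membered ether, via alkylborane 25 (not isolated)
Conditions: 9-BBN-H, THF, rt; then slow addition to Pd(dppf)Cl2 (20 mol%), AsPh3, Cs2CO3, DMF/THF/H2O, 1 mM, rt
Reagents that add atoms: none
Why: B-alkyl Suzuki–Miyaura macrocyclisation: 9-BBN hydroborates only the monosubstituted C3=C4 alkene (boron at C4) and zerovalent palladium couples this C(sp3) borane with the C5 vinyl iodide with retention of the (5Z) geometry, closing the 13-membered ring under high dilution.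

Step 22
Reactants: 26 bridged 13-membered ether
Product: 28 ten-membered carbocycle 9-O-TIPS ether, via lithium alkoxide 27 (not isolated)
Conditions: n-BuLi (1.5 equiv), THF, −78 to −40 °C; then i-Pr3SiOTf, −78 to 0 °C
Reagents that add atoms: triisopropylsilyl trifluoromethanesulfonate CC(C)[Si](C(C)C)(C(C)C)OS(=O)(=O)C(F)(F)F
Why: n-BuLi removes a C9 proton, the only primary position that is both α to oxygen and pentadienylic, and the carbanion undergoes a concerted suprafacial [2,3]-Wittig shift through a five-membered envelope (C9, O, C12, C11, C10): C9–C10 forms as C12–O breaks, the ring-A double bond moves from C10=C11 to C11=C12, and the oxygen becomes the C9 alkoxide, which is silylated in the same flask. The closest known reaction type is the [2,3]-Wittig ring contraction of 13-membered diallylic and allyl propargyl ethers to ten-membered carbocycles used for germacranes and cembranoids. The ten-membered ring C1–C10 closes by contraction of the 13-membered ether, a transannular bond formation in which O, C12 and C11 leave the large ring. C10 is set by 1,3-chirality transfer, the new bond forming on the β face from which the pseudoaxial C12–O bond departs; C9 is set by the envelope with C8 exo (anti to C11), the normal arrangement for a (Z)-type allyl terminus (C1 cis to C12) and the one the C2–C8 tether allows. The step needs regioselective metalation and [2,3] over [1,2] shift: the first is secured by the doubly activated C9–H2, the second by low temperature and by the BDA acetal, which locks ring A in the half-chair holding C12–O pseudoaxial and parallel to the π system.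

Step 23
Reactants: 28 9-O-TIPS carbocycle
Product: 29 C19 alcohol
Conditions: HF·pyridine, pyridine, THF, 0 °C
Reagents that add atoms: none
Why: Buffered fluoride cleaves the primary TBS ether selectively; the hindered secondary TIPS ether and the BDA acetal should remain.

Step 24
Reactants: 29 C19 alcohol
Product: 30 7,8,19-triol
Conditions: OsO4 (1.05 equiv), TMEDA, CH2Cl2, −78 °C; then aq. NaHSO3, THF, rt
Reagents that add atoms: osmium tetroxide O=[Os](=O)(=O)=O
Why: Hydrogen-bond-directed (Donohoe) osmylation: the free homoallylic C19 hydroxyl steers OsO4·TMEDA to C7=C8 and away from C5=C6 and C11=C12, and syn addition occurs on the peripheral face of the (Z)-cycloalkene anti to C10 with H9 eclipsing the double bond (allylic 1,3-strain with C6), which should give the 7,8-cis and 8,9-trans arrangement of the target.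

Step 25
Reactants: 30 triol
Product: 32 hydroxy lactone, via lactol 31 (not isolated)
Conditions: TEMPO (20 mol%), PhI(OAc)2 (3 equiv), CH2Cl2, rt
Reagents that add atoms: none
Why: TEMPO/PhI(OAc)2 oxidative lactonisation: the primary C19 alcohol is oxidised first, the aldehyde is trapped as the lactol by the C7 hydroxyl (O9 is silylated and O8 would give a four-membered ring) and oxidised to the γ-lactone; no stereocentre changes.

Step 26
Reactants: 32 hydroxy lactone
Product: 33 C2 alcohol
Conditions: DDQ, CH2Cl2/pH 7 buffer, 0 °C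
Reagents that add atoms: none
Why: Oxidative cleavage of the PMB ether by DDQ (benzylic hydride abstraction, then hydrolysis) leaves the lactone, silyl ether and acetal untouched.

Step 27
Reactants: 33 C2 alcohol
Product: 34 C2 propanoate
Conditions: (EtCO)2O, DMAP, Et3N, CH2Cl2, rt
Reagents that add atoms: propanoic anhydride CCC(=O)OC(=O)CC
Why: DMAP-catalysed acylation of the secondary C2 hydroxyl; the tertiary C8 hydroxyl should not react under these conditions.

Step 28
Reactants: 34 C2 propanoate
Product: 35 13,14-diol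
Conditions: CF3CO2H/H2O (9:1), 0 °C, short reaction time
Reagents that add atoms: none
Why: Aqueous acid hydrolysis of the BDA diacetal frees the trans-13,14-diol; the TIPS ether, lactone and propanoate should survive the brief treatment.

Step 29
Reactants: 35 13,14-diol
Product: 36 9-O-TIPS ether of the target
Conditions: (n-PrCO)2O, DMAP, pyridine, 40 °C
Reagents that add atoms: butanoic anhydride CCCC(=O)OC(=O)CCC
Why: DMAP-catalysed double acylation of the two secondary hydroxyls; O8 (tertiary) and O9 (silylated) stay untouched.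

Step 30
Reactants: 36 9-O-TIPS ether
Product: 37 target CNP0138989.1
Conditions: HF·pyridine, THF, rt to 40 °C
Reagents that add atoms: none
Why: Ester-compatible fluoride desilylation frees the C9 hydroxyl.

**Compound list**
1 | methyl (S)-3-hydroxy-2-methylpropanoate (Roche ester) | COC(=O)[C@@H](C)CO | starting material
2 | methyl (S)-3-(tert-butyldimethylsilyloxy)-2-methylpropanoate | COC(=O)[C@@H](C)CO[Si](C)(C)C(C)(C)C | intermediate
3 | (S)-3-(tert-butyldimethylsilyloxy)-2-methylpropanal | O=C[C@@H](C)CO[Si](C)(C)C(C)(C)C | intermediate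
4 | (R)-tert-butyldimethyl[(2-methylbut-3-yn-1-yl)oxy]silane | C#C[C@@H](C)CO[Si](C)(C)C(C)(C)C | intermediate
5 | methyl (R)-5-(tert-butyldimethylsilyloxy)-4-methylpent-2-ynoate | COC(=O)C#C[C@@H](C)CO[Si](C)(C)C(C)(C)C | intermediate
6 | methyl (2Z,4R)-5-(tert-butyldimethylsilyloxy)-3-(hydroxymethyl)-4-methylpent-2-enoate | COC(=O)/C=C(\CO)[C@@H](C)CO[Si](C)(C)C(C)(C)C | intermediate
7 | 4-[(2R)-1-(tert-butyldimethylsilyloxy)propan-2-yl]furan-2(5H)-one | O=C1C=C([C@@H](C)CO[Si](C)(C)C(C)(C)C)CO1 | intermediate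
8 | 4-[(2R)-1-(tert-butyldimethylsilyloxy)propan-2-yl]-2,5-dihydrofuran-2-ol (anomer mixture) | OC1C=C([C@@H](C)CO[Si](C)(C)C(C)(C)C)CO1 | intermediate
9 | (2Z,4Z)-2-[(2R)-1-(tert-butyldimethylsilyloxy)propan-2-yl]-5-iodohexa-2,4-dien-1-ol | C/C(I)=C/C=C(\CO)[C@@H](C)CO[Si](C)(C)C(C)(C)C | intermediate
10 | tert-butyl{[(2R,3Z,5Z)-3-(bromomethyl)-6-iodo-2-methylhepta-3,5-dien-1-yl]oxy}dimethylsilane | C/C(I)=C/C=C(\CBr)[C@@H](C)CO[Si](C)(C)C(C)(C)C | intermediate
11 | 2,3-O-isopropylidene-L-erythronolactone, (3aS,6aS)-2,2-dimethyldihydrofuro[3,4-d][1,3]dioxol-4(3aH)-one (enantiomer of the isoascorbic acid-derived lactone) | CC1(C)O[C@H]2COC(=O)[C@H]2O1 | starting material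
12 | 1-deoxy-3,4-O-isopropylidene-L-erythro-pent-2-ulofuranose (methyl hemiketal of 11, anomer mixture) | CC1(C)O[C@H]2COC(C)(O)[C@H]2O1 | intermediate
13 | [(4S,5R)-2,2-dimethyl-5-(prop-1-en-2-yl)-1,3-dioxolan-4-yl]methanol (C11–C14, C20) | C=C(C)[C@H]1OC(C)(C)O[C@H]1CO | intermediate
14 | 2-methyl-2-vinyloxirane (isoprene monoxide, racemic) | C=CC1(C)CO1 | starting material
15 | (1R,2S)-1-[(4S,5R)-2,2-dimethyl-5-(prop-1-en-2-yl)-1,3-dioxolan-4-yl]-2-methyl-2-vinylpropane-1,3-diol (14α-OH; C1 quaternary with CH3, vinyl, CH2OH) | C=C(C)[C@H]1OC(C)(C)O[C@H]1[C@H](O)[C@@](C)(C=C)CO | intermediate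
16 | ring-A acetonide diol: cyclohex-10-ene with 12β,13β-O-isopropylidene, 14α-OH, C1 bearing β-CH3 and α-CH2OH, C11 methyl | CC2(C)O[C@@H]1[C@H](O2)C(C)=C[C@@](C)(CO)[C@H]1O | intermediate
17 | ring-A hydroxy aldehyde (16 with C2 as CHO) | CC2(C)O[C@@H]1[C@H](O2)C(C)=C[C@@](C)(C=O)[C@H]1O | intermediate
18 | ring-A BDA alcohol: 13β,14α-O-(2,3-dimethoxybutane-2,3-diyl), 12β-OH, C2 as dimethyl acetal | CO[C@@]4(C)O[C@@H]1[C@H](O)C(C)=C[C@@](C)(C(OC)OC)[C@H]1O[C@]4(C)OC | intermediate
19 | ether acetal: 12β-O-ether of 18 with the (5Z,7Z)-5-iodo-diene chain C5–C9 carrying (17R)-CH(CH3)CH2OTBS at C8 | CO[C@@]4(C)O[C@@H]1[C@H](OC/C(=C\C=C(\C)I)[C@@H](C)CO[Si](C)(C)C(C)(C)C)C(C)=C[C@@](C)(C(OC)OC)[C@H]1O[C@]4(C)OC | intermediate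
20 | ether aldehyde (19 with C2 as CHO) | CO[C@@]4(C)O[C@@H]1[C@H](OC/C(=C\C=C(\C)I)[C@@H](C)CO[Si](C)(C)C(C)(C)C)C(C)=C[C@@](C)(C=O)[C@H]1O[C@]4(C)OC | intermediate
21 | allylic alcohols (C2 epimers; C2 bears OH and vinyl) | CO[C@@]4(C)O[C@@H]1[C@H](OC/C(=C\C=C(\C)I)[C@@H](C)CO[Si](C)(C)C(C)(C)C)C(C)=C[C@@](C)(C(O)C=C)[C@H]1O[C@]4(C)OC | intermediate
22 | vinyl ketone (C2 ketone) | CO[C@@]4(C)O[C@@H]1[C@H](OC/C(=C\C=C(\C)I)[C@@H](C)CO[Si](C)(C)C(C)(C)C)C(C)=C[C@@](C)(C(=O)C=C)[C@H]1O[C@]4(C)OC | intermediate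
23 | (2S)-allylic alcohol | CO[C@@]4(C)O[C@@H]1[C@H](OC/C(=C\C=C(\C)I)[C@@H](C)CO[Si](C)(C)C(C)(C)C)C(C)=C[C@@](C)([C@@H](O)C=C)[C@H]1O[C@]4(C)OC | intermediate
24 | (2S)-PMB ether | CO[C@@]4(C)O[C@@H]1[C@H](OC/C(=C\C=C(\C)I)[C@@H](C)CO[Si](C)(C)C(C)(C)C)C(C)=C[C@@](C)([C@@H](OCc3ccc(OC)cc3)C=C)[C@H]1O[C@]4(C)OC | intermediate
25 | alkylborane (C4 bound to 9-BBN boron) | CO[C@@]4(C)O[C@@H]1[C@H](OC/C(=C\C=C(\C)I)[C@@H](C)CO[Si](C)(C)C(C)(C)C)C(C)=C[C@@](C)([C@@H](OCc3ccc(OC)cc3)CCB5C6CCCC5CCC6)[C@H]1O[C@]4(C)OC | intermediate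
26 | bridged 13-membered ether: O12–C9 ether and C1–C2 chain span ring A (C10=C11); (5Z,7Z)-diene; 2-OPMB; 13,14-BDA; C19 OTBS | CO[C@@]4(C)O[C@@H]1[C@@H]2OC/C([C@@H](C)CO[Si](C)(C)C(C)(C)C)=C\C=C(\C)CC[C@H](OCc3ccc(OC)cc3)[C@](C)(C=C2C)[C@H]1O[C@]4(C)OC | intermediate
27 | lithium C9 alkoxide of the ten-membered carbocycle (C11=C12; (5Z,7Z)-diene) | CO[C@@]4(C)O[C@@H]1C=C(C)[C@@H]2[C@H](O[Li])/C([C@@H](C)CO[Si](C)(C)C(C)(C)C)=C\C=C(\C)CC[C@H](OCc3ccc(OC)cc3)[C@@]2(C)[C@H]1O[C@]4(C)OC | intermediate
28 | ten-membered carbocycle 9-O-TIPS ether (C9 and C10 as in the target) | CO[C@@]4(C)O[C@@H]1C=C(C)[C@@H]2[C@H](O[Si](C(C)C)(C(C)C)C(C)C)/C([C@@H](C)CO[Si](C)(C)C(C)(C)C)=C\C=C(\C)CC[C@H](OCc3ccc(OC)cc3)[C@@]2(C)[C@H]1O[C@]4(C)OC | intermediate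
29 | C19 alcohol | CO[C@@]4(C)O[C@@H]1C=C(C)[C@@H]2[C@H](O[Si](C(C)C)(C(C)C)C(C)C)/C([C@@H](C)CO)=C\C=C(\C)CC[C@H](OCc3ccc(OC)cc3)[C@@]2(C)[C@H]1O[C@]4(C)OC | intermediate
30 | 7,8,19-triol (C7 and C8 as in the target) | CO[C@@]4(C)O[C@@H]1C=C(C)[C@@H]2[C@H](O[Si](C(C)C)(C(C)C)C(C)C)[C@](O)([C@@H](C)CO)[C@@H](O)/C=C(/C)CC[C@H](OCc3ccc(OC)cc3)[C@@]2(C)[C@H]1O[C@]4(C)OC | intermediate
31 | lactol (C19 hemiacetal with O7, anomer mixture) | CO[C@@]4(C)O[C@@H]1C=C(C)[C@@H]2[C@H](O[Si](C(C)C)(C(C)C)C(C)C)[C@@]3(O)[C@H](/C=C(/C)CC[C@H](OCc5ccc(OC)cc5)[C@@]2(C)[C@H]1O[C@]4(C)OC)OC(O)[C@@H]3C | intermediate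
32 | hydroxy lactone (8-OH, 9-OTIPS, 2-OPMB, 13,14-BDA) | CO[C@@]4(C)O[C@@H]1C=C(C)[C@@H]2[C@H](O[Si](C(C)C)(C(C)C)C(C)C)[C@@]3(O)[C@H](/C=C(/C)CC[C@H](OCc5ccc(OC)cc5)[C@@]2(C)[C@H]1O[C@]4(C)OC)OC(=O)[C@@H]3C | intermediate
33 | C2 alcohol | CO[C@@]4(C)O[C@@H]1C=C(C)[C@@H]2[C@H](O[Si](C(C)C)(C(C)C)C(C)C)[C@@]3(O)[C@H](/C=C(/C)CC[C@H](O)[C@@]2(C)[C@H]1O[C@]4(C)OC)OC(=O)[C@@H]3C | intermediate
34 | C2 propanoate | CO[C@@]4(C)O[C@@H]1C=C(C)[C@@H]2[C@H](O[Si](C(C)C)(C(C)C)C(C)C)[C@@]3(O)[C@H](/C=C(/C)CC[C@H](OC(=O)CC)[C@@]2(C)[C@H]1O[C@]4(C)OC)OC(=O)[C@@H]3C | intermediate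
35 | 13,14-diol | O[C@@H]1C=C(C)[C@@H]2[C@H](O[Si](C(C)C)(C(C)C)C(C)C)[C@@]3(O)[C@H](/C=C(/C)CC[C@H](OC(=O)CC)[C@@]2(C)[C@H]1O)OC(=O)[C@@H]3C | intermediate
36 | 9-O-TIPS ether of the target | CCCC(=O)O[C@@H]1C=C(C)[C@@H]2[C@H](O[Si](C(C)C)(C(C)C)C(C)C)[C@@]3(O)[C@H](/C=C(/C)CC[C@H](OC(=O)CC)[C@@]2(C)[C@H]1OC(=O)CCC)OC(=O)[C@@H]3C | intermediate
37 | CNP0138989.1 | CCCC(=O)O[C@@H]1C=C(C)[C@@H]2[C@H](O)[C@@]3(O)[C@H](/C=C(/C)CC[C@H](OC(=O)CC)[C@@]2(C)[C@H]1OC(=O)CCC)OC(=O)[C@@H]3C | target

**Step count and risks**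
Total: 30 steps. Longest linear sequence: 24 steps (steps 1–8, then 15–30, from compound 1); the ring-A branch from 11 is 22 steps.

Step 22 (ring contraction). Metalation may occur at the C12 methine or the PMB benzylic position instead of C9, or the strained trans-bridged ether may undergo a [1,2]-shift. The fallback exchanges the order of the two ring events, which also avoids the 13-membered ring of step 21. It sets out from 24: lithium 2,2,6,6-tetramethylpiperidide (THF, −78 °C), an amide base that spares the vinyl iodide, should give by acyclic [2,3]-Wittig rearrangement the homoallylic alcohol F1, with C10 again set by transfer from C12 and C9 by the exo envelope. Silylation (i-Pr3SiOTf, 2,6-lutidine) gives the silyl ether F2. Hydroboration with 9-BBN gives the alkylborane F3, and B-alkyl Suzuki–Miyaura coupling (Pd(dppf)Cl2, AsPh3, Cs2CO3, high dilution) closes the ten-membered ring at C4–C5, returning to the route at 28.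

Step 24 (osmylation). Site selectivity between C7=C8 and C5=C6 or facial selectivity on the ten-membered ring may be poor. The fallback sets out from 29 and replaces dihydroxylation by epoxidation and a π-allyl palladium lactonisation. VO(acac)2/t-BuOOH epoxidation directed by the homoallylic C19 hydroxyl gives the 7,8-epoxy alcohol F4. TEMPO/PhI(OAc)2 and then NaClO2 oxidise C19 to the epoxy acid F5. Pd(PPh3)4 ionises the vinyl epoxide at C7 with inversion, and the carboxylate attacks C7 with a second inversion (net retention), returning to the route at 32.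

Step 11 (iridium coupling). The catalyst has to override the Felkin preference of the transient α-alkoxy aldehyde, so diastereocontrol may erode or the aldehyde may epimerise. The fallback sets out from 13 and 14 and uses a stoichiometric allylboron reagent. Swern oxidation of 13 gives the aldehyde F6. Borylative ring opening of 14 (B2pin2, Ni(cod)2, PCy3) gives the (E)-allylboronate F7. Chiral phosphoric acid-catalysed allylboration of F6 with F7 (closed chair, the E geometry giving the same anti relationship) returns to the route at 15 after hydrolysis.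

Further compounds
F1 | step 22 | acyclic rearranged C9 alcohol (C9–C10 bond formed, C11=C12, C5 vinyl iodide, C2 vinyl carbinol PMB ether) | CO[C@@]4(C)O[C@@H]1C=C(C)[C@H]([C@H](O)/C([C@@H](C)CO[Si](C)(C)C(C)(C)C)=C\C=C(\C)I)[C@@](C)([C@@H](OCc3ccc(OC)cc3)C=C)[C@H]1O[C@]4(C)OC
F2 | step 22 | 9-O-TIPS ether of F1 | CO[C@@]4(C)O[C@@H]1C=C(C)[C@H]([C@H](O[Si](C(C)C)(C(C)C)C(C)C)/C([C@@H](C)CO[Si](C)(C)C(C)(C)C)=C\C=C(\C)I)[C@@](C)([C@@H](OCc3ccc(OC)cc3)C=C)[C@H]1O[C@]4(C)OC
F3 | step 22 | alkylborane of F2 (C4 bound to 9-BBN boron) | CO[C@@]4(C)O[C@@H]1C=C(C)[C@H]([C@H](O[Si](C(C)C)(C(C)C)C(C)C)/C([C@@H](C)CO[Si](C)(C)C(C)(C)C)=C\C=C(\C)I)[C@@](C)([C@@H](OCc3ccc(OC)cc3)CCB5C6CCCC5CCC6)[C@H]1O[C@]4(C)OC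
F4 | step 24 | 7,8-epoxy C19 alcohol | CO[C@@]4(C)O[C@@H]1C=C(C)[C@@H]2[C@H](O[Si](C(C)C)(C(C)C)C(C)C)[C@@]3([C@@H](C)CO)O[C@H]3/C=C(/C)CC[C@H](OCc5ccc(OC)cc5)[C@@]2(C)[C@H]1O[C@]4(C)OC
F5 | step 24 | 7,8-epoxy C19 carboxylic acid | CO[C@@]4(C)O[C@@H]1C=C(C)[C@@H]2[C@H](O[Si](C(C)C)(C(C)C)C(C)C)[C@@]3([C@@H](C)C(=O)O)O[C@H]3/C=C(/C)CC[C@H](OCc5ccc(OC)cc5)[C@@]2(C)[C@H]1O[C@]4(C)OC
F6 | step 11 | (4R,5R)-2,2-dimethyl-5-(prop-1-en-2-yl)-1,3-dioxolane-4-carbaldehyde | C=C(C)[C@H]1OC(C)(C)O[C@H]1C=O
F7 | step 11 | (E)-2-methyl-4-(4,4,5,5-tetramethyl-1,3,2-dioxaborolan-2-yl)but-2-en-1-ol | OC/C(C)=C/CB1OC(C)(C)C(C)(C)O1
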